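**Retrosynthetic overview**
1. The two formyl groups are added last (Vilsmeier). Before that, C9′–aryl and C9′–isobutyl are made in one operation from a C1 aldehyde, phloroglucinol and isobutylmagnesium bromide via an ortho-quinone methide.
2. The aldehyde comes from the C1 ketone of a 4α,11-diol, itself from double Mukaiyama hydration of a β-selinene-type diene (C4=CH2 by Wittig).
3. Key step: an allyl cation on the side chain is trapped by a vinyl cyclopentanol, and a 1,2-shift of quaternary C10 (C4 to C5) expands the cyclopentanol to the cyclohexanone. Ring B (C6–C7 bond) and ring A (ring expansion) form together.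
4. The cyclopentanol comes from 2-methylcyclopentane-1,3-dione, acrolein, and isopropenyl- and vinylmagnesium bromide; absolute configuration comes from a desymmetrizing transfer hydrogenation.
5. Phloroglucinol comes from resorcinol by C–H borylation and oxidation.

Assumption and convention: the three commercial Grignard solutions are taken as starting materials. Eudesmane numbering is used (decalin C1–C10, C11 = carbinol carbon on C7, C15 = C4 methyl, C9′ = benzylic carbon; β = face of the C10 methyl), and decalin names imply 5α-H, 7β side chain and 10β-methyl unless stated.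

**Route**

Step 1
Reactants: 1 resorcinol
Product: 3 phloroglucinol, via triborylated resorcinol 2 (not isolated)
Conditions: HBpin (4 equiv), [Ir(OMe)(cod)]2 (1.5 mol%), 4,4′-di-tert-butyl-2,2′-bipyridine (3 mol%), THF, 80 °C; then KHSO5 (Oxone), acetone–H2O, 0 → 25 °C
Reagents that add atoms: pinacolborane CC1(C)OBOC1(C)C; potassium peroxymonosulfate [K+].[O-]S(=O)(=O)OO
Why: Iridium-catalysed C–H borylation is sterically controlled, so after in situ O-borylation only C5 (the one C–H not ortho to a substituent) is borylated, and boronate oxidation gives the third hydroxyl.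

Step 2
Reactants: 4 2-methylcyclopentane-1,3-dione; 5 acrolein
Product: 6 2-methyl-2-(3-oxopropyl)cyclopentane-1,3-dione
Conditions: H2O, 25 °C
Reagents that add atoms: none
Why: Michael addition of the acidic 1,3-diketone to acrolein gives the quaternary carbon (future C10), which is still prochiral.

Step 3
Reactants: 6 2-methyl-2-(3-oxopropyl)cyclopentane-1,3-dione; 7 isopropenylmagnesium bromide
Product: 9 2-methyl-5-(1-methyl-2,5-dioxocyclopentyl)pent-1-en-3-yl diethyl phosphate, via bromomagnesium alkoxide 8 (not isolated)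
Conditions: 7 (1.05 equiv), THF, −78 °C; then ClP(O)(OEt)2, DMAP (cat.), −78 → 0 °C
Reagents that add atoms: diethyl chlorophosphate CCOP(=O)(Cl)OCC
Why: Grignard 1,2-addition goes to the aldehyde (the most electrophilic carbonyl) and the alkoxide is phosphorylated in the same flask; the new carbinol centre is racemic and is destroyed in step 7.

Step 4
Reactants: 9 2-methyl-5-(1-methyl-2,5-dioxocyclopentyl)pent-1-en-3-yl diethyl phosphate
Product: 10 5-[(1S,2S)-2-hydroxy-1-methyl-5-oxocyclopentyl]-2-methylpent-1-en-3-yl diethyl phosphate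
Conditions: RuCl(p-cymene)[(S,S)-TsDPEN] (1 mol%), HCO2H–Et3N (5:2), CH2Cl2, 25 °C
Reagents that add atoms: none
Why: Noyori–Ikariya asymmetric transfer hydrogenation desymmetrizes the prochiral 2,2-disubstituted 1,3-diketone; reducing one enantiotopic carbonyl from the methyl face fixes the quaternary centre (future C10) and gives the hydroxyl cis to the side chain (the catalyst antipode would give ent-10).

Step 5
Reactants: 10 5-[(1S,2S)-2-hydroxy-1-methyl-5-oxocyclopentyl]-2-methylpent-1-en-3-yl diethyl phosphate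
Product: 11 2-methyl-5-[(1S,2S)-1-methyl-5-oxo-2-(triethylsilyloxy)cyclopentyl]pent-1-en-3-yl diethyl phosphate
Conditions: TESCl, imidazole, DMF, 0 → 25 °C
Reagents that add atoms: chlorotriethylsilane CC[Si](Cl)(CC)CC
Why: Silylation keeps the hydroxyl from trapping the allyl cation in step 7 and leaves the neighbouring quaternary carbon without a carbonyl, which should make it the better migrating group.

Step 6
Reactants: 11 2-methyl-5-[(1S,2S)-1-methyl-5-oxo-2-(triethylsilyloxy)cyclopentyl]pent-1-en-3-yl diethyl phosphate; 12 vinylmagnesium bromide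
Product: 13 5-[(1S,2S,5S)-2-ethenyl-2-hydroxy-1-methyl-5-(triethylsilyloxy)cyclopentyl]-2-methylpent-1-en-3-yl diethyl phosphate
Conditions: 12 (1.5 equiv), CeCl3, THF, −78 °C; aq. NH4Cl
Reagents that add atoms: none
Why: Organocerium 1,2-addition to the hindered ketone from the face away from the side chain and the silyl ether (vinyl cis to methyl) leaves the phosphate untouched at −78 °C; this carbinol centre becomes the C4 carbonyl in step 7.

Step 7
Reactants: 13 5-[(1S,2S,5S)-2-ethenyl-2-hydroxy-1-methyl-5-(triethylsilyloxy)cyclopentyl]-2-methylpent-1-en-3-yl diethyl phosphate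
Product: 15 1α-(triethylsilyloxy)-15-nor-5α-eudesm-11-en-4-one, via cis-fused C5 epimer 14 (not isolated)
Conditions: HFIP–CH2Cl2 (4:1), 2,6-di-tert-butyl-4-methylpyridine (1.5 equiv), 0 → 40 °C; then DBU (0.2 equiv), CH2Cl2, 25 °C
Reagents that add atoms: none
Why: Proposed new method: solvolysis of the allylic phosphate in HFIP gives a 2-methylallyl cation that the vinyl terminus (C6) attacks at C7, and the developing C5 cation is quenched by a 1,2-shift of quaternary C10 from C4 to C5 with retention (semipinacol ring expansion, cyclopentanol to cyclohexanone), so both six-membered rings form at once; a chair-like ring-B array with the C10 methyl axial and the isopropenyl group equatorial sets C7, DBU equilibrates C5 to the trans fusion, and the closest known reactions are the Prins–pinacol ring-enlarging annulation and cation–olefin cyclizations started from allylic phosphates.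

Step 8
Reactants: 15 1α-(triethylsilyloxy)-15-nor-5α-eudesm-11-en-4-one
Product: 16 1α-(triethylsilyloxy)eudesma-4(15),11-diene
Conditions: Ph3PCH3Br, KOtBu, THF, 0 → 25 °C
Reagents that add atoms: methyltriphenylphosphonium bromide C[P+](c1ccccc1)(c1ccccc1)c1ccccc1.[Br-]
Why: Wittig methylenation of the only ketone installs C15; C5 stays trans, which is the thermodynamic ring fusion.

Step 9
Reactants: 16 1α-(triethylsilyloxy)eudesma-4(15),11-diene
Product: 18 eudesma-4(15),11-dien-1-one, via dienol 17 (not isolated)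
Conditions: TBAF, THF, 0 → 25 °C; then Dess–Martin periodinane, pyridine, CH2Cl2, 25 °C
Reagents that add atoms: none
Why: Fluoride desilylation then Dess–Martin oxidation return the C1 carbonyl needed for homologation; no stereocentre is touched.

Step 10
Reactants: 18 eudesma-4(15),11-dien-1-one
Product: 20 4α,11-dihydroxyeudesman-1-one, via bis(hydroperoxide) 19 (not isolated)
Conditions: Mn(dpm)3 (10 mol%), PhSiH3, O2 (1 atm), iPrOH–CH2Cl2, 0 °C; then PPh3
Reagents that add atoms: dioxygen O=O
Why: Mukaiyama hydration (hydrogen-atom transfer, Markovnikov) converts both 1,1-disubstituted alkenes to tertiary alcohols; the C4 radical is trapped by O2 from the equatorial α face, away from the axial C10 methyl, giving 4α-OH/4β-CH3.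

Step 11
Reactants: 20 4α,11-dihydroxyeudesman-1-one
Product: 22 1β-formyleudesmane-4α,11-diol, via enol ether 21 (not isolated)
Conditions: MeOCH2PPh3Cl, KOtBu (excess), THF, 0 → 60 °C; then PPTS, acetone–H2O, 40 °C; then K2CO3, MeOH, 25 °C
Reagents that add atoms: (methoxymethyl)triphenylphosphonium chloride COC[P+](c1ccccc1)(c1ccccc1)c1ccccc1.[Cl-]; water O
Why: Wittig methoxymethylenation and enol ether hydrolysis add the carbon that becomes C9′, and base epimerization puts the formyl group equatorial, which sets C1 (β) under thermodynamic control.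

Step 12
Reactants: 22 1β-formyleudesmane-4α,11-diol; 3 phloroglucinol; 23 isobutylmagnesium bromide
Product: 26 1β-[(1S)-3-methyl-1-(2,4,6-trihydroxyphenyl)butyl]eudesmane-4α,11-diol, via benzylic alcohol 24 (not isolated), via ortho-quinone methide 25 (not isolated)
Conditions: 3 (3 equiv) and 23 in THF–toluene, 0 °C; add 22, 25 → 70 °C; then more 23 (excess), 70 °C; aq. NH4Cl
Reagents that add atoms: none
Why: Casiraghi-type ortho-hydroxyalkylation of the magnesium phenoxide, elimination to the ortho-quinone methide and 1,4-addition of the Grignard reagent; with C1–H eclipsing the exocyclic C=C (1,3-allylic strain) the isobutyl group adds anti to quaternary C10, which by this model gives (9′S).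

Step 13
Reactants: 26 1β-[(1S)-3-methyl-1-(2,4,6-trihydroxyphenyl)butyl]eudesmane-4α,11-diol
Product: 28 target, via bis(iminium) salt 27 (not isolated)
Conditions: POCl3 (2.5 equiv), DMF, EtOAc, 0 → 25 °C; then aq. NaOAc
Reagents that add atoms: N,N-dimethylformamide CN(C)C=O; water O
Why: Double Vilsmeier–Haack formylation (electrophilic aromatic substitution) of the very electron-rich phloroglucinol ring at its two free positions; no stereocentre is touched.

**Compound list**
1 | resorcinol | Oc1cccc(O)c1 | starting material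
2 | 1,3-bis(pinacolboryloxy)-5-(pinacolboryl)benzene | CC1(C)OB(Oc2cc(OB3OC(C)(C)C(C)(C)O3)cc(B3OC(C)(C)C(C)(C)O3)c2)OC1(C)C | intermediate
3 | phloroglucinol | Oc1cc(O)cc(O)c1 | intermediate
4 | 2-methylcyclopentane-1,3-dione | CC1C(=O)CCC1=O | starting material
5 | acrolein | C=CC=O | starting material
6 | 2-methyl-2-(3-oxopropyl)cyclopentane-1,3-dione | CC1(CCC=O)C(=O)CCC1=O | intermediate
7 | isopropenylmagnesium bromide | C=C(C)[Mg]Br | starting material
8 | bromomagnesium 2-methyl-5-(1-methyl-2,5-dioxocyclopentyl)pent-1-en-3-olate (racemic) | C=C(C)C(O[Mg]Br)CCC1(C)C(=O)CCC1=O | intermediate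
9 | 2-methyl-5-(1-methyl-2,5-dioxocyclopentyl)pent-1-en-3-yl diethyl phosphate (racemic) | C=C(C)C(OP(=O)(OCC)OCC)CCC1(C)C(=O)CCC1=O | intermediate
10 | 5-[(1S,2S)-2-hydroxy-1-methyl-5-oxocyclopentyl]-2-methylpent-1-en-3-yl diethyl phosphate (OH cis to side chain; both epimers at the phosphate carbon) | C=C(C)C(OP(=O)(OCC)OCC)CC[C@@]1(C)[C@@H](O)CCC1=O | intermediate
11 | 2-methyl-5-[(1S,2S)-1-methyl-5-oxo-2-(triethylsilyloxy)cyclopentyl]pent-1-en-3-yl diethyl phosphate | C=C(C)C(OP(=O)(OCC)OCC)CC[C@@]1(C)[C@@H](O[Si](CC)(CC)CC)CCC1=O | intermediate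
12 | vinylmagnesium bromide | C=C[Mg]Br | starting material
13 | 5-[(1S,2S,5S)-2-ethenyl-2-hydroxy-1-methyl-5-(triethylsilyloxy)cyclopentyl]-2-methylpent-1-en-3-yl diethyl phosphate (vinyl cis to methyl) | C=C(C)C(OP(=O)(OCC)OCC)CC[C@@]1(C)[C@@H](O[Si](CC)(CC)CC)CC[C@]1(O)C=C | intermediate
14 | 1α-(triethylsilyloxy)-15-nor-5β-eudesm-11-en-4-one (cis-fused) | C=C(C)[C@@H]1CC[C@@]2(C)[C@@H](O[Si](CC)(CC)CC)CCC(=O)[C@H]2C1 | intermediate
15 | 1α-(triethylsilyloxy)-15-nor-5α-eudesm-11-en-4-one | C=C(C)[C@@H]1CC[C@@]2(C)[C@@H](O[Si](CC)(CC)CC)CCC(=O)[C@@H]2C1 | intermediate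
16 | 1α-(triethylsilyloxy)eudesma-4(15),11-diene | C=C(C)[C@@H]1CC[C@@]2(C)[C@@H](O[Si](CC)(CC)CC)CCC(=C)[C@@H]2C1 | intermediate
17 | eudesma-4(15),11-dien-1α-ol | C=C(C)[C@@H]1CC[C@@]2(C)[C@@H](O)CCC(=C)[C@@H]2C1 | intermediate
18 | eudesma-4(15),11-dien-1-one | C=C(C)[C@@H]1CC[C@@]2(C)C(=O)CCC(=C)[C@@H]2C1 | intermediate
19 | 4α,11-dihydroperoxyeudesman-1-one | CC(C)(OO)[C@@H]1CC[C@@]2(C)C(=O)CC[C@@](C)(OO)[C@@H]2C1 | intermediate
20 | 4α,11-dihydroxyeudesman-1-one | CC(C)(O)[C@@H]1CC[C@@]2(C)C(=O)CC[C@@](C)(O)[C@@H]2C1 | intermediate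
21 | 1-(methoxymethylidene)eudesmane-4α,11-diol (E/Z) | COC=C1CC[C@@](C)(O)[C@@H]2C[C@H](C(C)(C)O)CC[C@@]12C | intermediate
22 | 1β-formyleudesmane-4α,11-diol | CC(C)(O)[C@@H]1CC[C@@]2(C)[C@H](C=O)CC[C@@](C)(O)[C@@H]2C1 | intermediate
23 | isobutylmagnesium bromide | CC(C)C[Mg]Br | starting material
24 | 1β-[hydroxy(2,4,6-trihydroxyphenyl)methyl]eudesmane-4α,11-diol (carbinol epimers; magnesium salt in the flask) | OC(c1c(O)cc(O)cc1O)[C@@H]1CC[C@@](C)(O)[C@@H]2C[C@H](C(C)(C)O)CC[C@]21C | intermediate
25 | 6-[(4α,11-dihydroxyeudesman-1β-yl)methylidene]-3,5-dihydroxycyclohexa-2,4-dien-1-one | O=C1C=C(O)C=C(O)C1=C[C@@H]1CC[C@@](C)(O)[C@@H]2C[C@H](C(C)(C)O)CC[C@]21C | intermediate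
26 | 1β-[(1S)-3-methyl-1-(2,4,6-trihydroxyphenyl)butyl]eudesmane-4α,11-diol | CC(C)C[C@H](c1c(O)cc(O)cc1O)[C@@H]1CC[C@@](C)(O)[C@@H]2C[C@H](C(C)(C)O)CC[C@]21C | intermediate
27 | 3,5-bis[(dimethyliminio)methyl] derivative of 26, dichloride | CC(C)C[C@H](c1c(O)c(C=[N+](C)C)c(O)c(C=[N+](C)C)c1O)[C@@H]1CC[C@@](C)(O)[C@@H]2C[C@H](C(C)(C)O)CC[C@]21C.[Cl-].[Cl-] | intermediate
28 | target | CC(C)C[C@H](c1c(O)c(C=O)c(O)c(C=O)c1O)[C@@H]1CC[C@@](C)(O)[C@@H]2C[C@H](C(C)(C)O)CC[C@]21C | target

**Step count**
Total steps: 13. Longest linear sequence: 12 (steps 2–13); step 1 is a one-step branch that joins at step 12.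

**Steps most likely to fail, with fallbacks**

Step 7 (the proposed new step). Risks: the allyl cation may eliminate or be captured by solvent before the seven-membered closure; C3 may migrate instead of C10; C7 selectivity is a prediction. Fallback with known chemistry, from 13 back to 15:
- Hydroxyl-directed epoxidation of the vinyl group (VO(acac)2, tBuOOH) gives epoxy alcohol F1.
- BF3·OEt2 at −78 °C effects the established semipinacol rearrangement of a 2,3-epoxy alcohol (C10 migrates to C5 as the epoxide opens) to the ring-expanded β-hydroxy ketone F2.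
- MsCl/Et3N, then DBU, gives the α-methylene ketone F3.
- Pd(PPh3)4, hexamethyldisilane and LiCl turn the allylic phosphate into the allylsilane F4.
- EtAlCl2 at −78 °C closes ring B by intramolecular Sakurai conjugate allylation (C7 to C6, isopropenyl regenerated, chair transition state with the isopropenyl group equatorial); DBU equilibration of C5 gives 15.

Step 12. Risks: poor solubility of the phloroglucinol magnesium salts, and β-hydride reduction of the quinone methide by the Grignard reagent. Fallback via a benzylic cation instead of the quinone methide, from 3 and 22 to 26: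
- 3 with BnBr/K2CO3 gives 1,3,5-tris(benzyloxy)benzene F5.
- Lithiation (nBuLi, TMEDA) and addition to 22 give the benzylic alcohol F6.
- Catalytic Sc(OTf)3 with methallyltrimethylsilane ionizes only the trialkoxybenzylic alcohol and gives the methallyl compound F7 (same anti-to-C10 facial control).
- H2 over Pd/C reduces the alkene to isobutyl and removes the three benzyl groups, giving 26.

Step 13. Risk: the chloroiminium reagent and HCl may dehydrate or chlorinate the two tertiary alcohols. Fallback under basic conditions, from 26 to 28: MgCl2, Et3N and paraformaldehyde in MeCN at reflux (Casnati–Skattebøl ortho-formylation) hydroxymethylate both free ring positions to the bis(hydroxymethyl) compound F8 in the flask, which formaldehyde oxidizes in situ (Oppenauer-type hydride transfer) to 28.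

**Further compounds**
F1 | step 7 | 5-[(1S,2R,5S)-2-hydroxy-1-methyl-2-(oxiran-2-yl)-5-(triethylsilyloxy)cyclopentyl]-2-methylpent-1-en-3-yl diethyl phosphate | C=C(C)C(OP(=O)(OCC)OCC)CC[C@@]1(C)[C@@H](O[Si](CC)(CC)CC)CC[C@]1(O)C1CO1
F2 | step 7 | 5-[(1R,6S)-2-(hydroxymethyl)-1-methyl-3-oxo-6-(triethylsilyloxy)cyclohexyl]-2-methylpent-1-en-3-yl diethyl phosphate | C=C(C)C(OP(=O)(OCC)OCC)CC[C@@]1(C)[C@@H](O[Si](CC)(CC)CC)CCC(=O)C1CO
F3 | step 7 | 2-methyl-5-[(1R,6S)-1-methyl-2-methylidene-3-oxo-6-(triethylsilyloxy)cyclohexyl]pent-1-en-3-yl diethyl phosphate | C=C(C)C(OP(=O)(OCC)OCC)CC[C@@]1(C)[C@@H](O[Si](CC)(CC)CC)CCC(=O)C1=C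
F4 | step 7 | (3R,4S)-3-methyl-2-methylidene-3-[4-methyl-5-(trimethylsilyl)pent-3-en-1-yl]-4-(triethylsilyloxy)cyclohexan-1-one (E/Z) | C[Si](C)(C)CC(C)=CCC[C@@]1(C)[C@@H](O[Si](CC)(CC)CC)CCC(=O)C1=C
F5 | step 12 | 1,3,5-tris(benzyloxy)benzene | c1ccc(COc2cc(OCc3ccccc3)cc(OCc3ccccc3)c2)cc1
F6 | step 12 | 1β-{hydroxy[2,4,6-tris(benzyloxy)phenyl]methyl}eudesmane-4α,11-diol | OC(c1c(OCc2ccccc2)cc(OCc2ccccc2)cc1OCc1ccccc1)[C@@H]1CC[C@@](C)(O)[C@@H]2C[C@H](C(C)(C)O)CC[C@]21C
F7 | step 12 | 1β-{(1S)-3-methyl-1-[2,4,6-tris(benzyloxy)phenyl]but-3-en-1-yl}eudesmane-4α,11-diol | C=C(C)C[C@H](c1c(OCc2ccccc2)cc(OCc2ccccc2)cc1OCc1ccccc1)[C@@H]1CC[C@@](C)(O)[C@@H]2C[C@H](C(C)(C)O)CC[C@]21C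
F8 | step 13 | 1β-{(1S)-1-[2,4,6-trihydroxy-3,5-bis(hydroxymethyl)phenyl]-3-methylbutyl}eudesmane-4α,11-diol | CC(C)C[C@H](c1c(O)c(CO)c(O)c(CO)c1O)[C@@H]1CC[C@@](C)(O)[C@@H]2C[C@H](C(C)(C)O)CC[C@]21C
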